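**Retrosynthetic overview**
- Last disconnection: both gem-dimethyl groups at once. The target comes from a fully aromatic methylene-bridged bis(acylphloroglucinol) by fourfold C-methylation, which dearomatises both rings in one operation (key step).
- The unsymmetrical diarylmethane comes from a directed Mannich / ortho-quinone methide cross-coupling of butyrylphloroglucinol (electrophile) with flopropione (nucleophile, in excess); the bridge carbon comes from Eschenmoser's salt.
- Butyrylphloroglucinol comes from phloroglucinol by Friedel–Crafts acylation.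
- No ring is constructed: ring A (butyryl-bearing) and ring B (propionyl-bearing) are pre-formed benzene rings of the phloroglucinol type, joined first and converted together into the two cyclohexadienone rings last.

Assumption: the target has no stereocentre (both CMe2 carbons carry identical methyls) and is achiral, so no enantiocontrol is needed; it is drawn as one of its interconverting enol tautomers, and flopropione is taken as a purchased catalogue compound.

**Step 1**
Reactants: 1 phloroglucinol (benzene-1,3,5-triol); 2 butanoyl chloride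
Product: 3 1-(2,4,6-trihydroxyphenyl)butan-1-one (butyrylphloroglucinol)
Conditions: AlCl3 (3.5 equiv), CH2Cl2/MeNO2, 0 °C to 40 °C, 4 h; then ice/1 M HCl
Reagents that add atoms: butanoyl chloride, CCCC(Cl)=O
Why: Friedel–Crafts C-acylation of the highly activated, threefold-symmetric ring, in which the first (chelated) acyl group deactivates the ring so that monoacylation dominates with one equivalent of acyl chloride; no stereocentre is formed.

**Step 2**
Reactants: 3 1-(2,4,6-trihydroxyphenyl)butan-1-one; 4 N,N-dimethylmethyleneiminium iodide (Eschenmoser's salt); 5 1-(2,4,6-trihydroxyphenyl)propan-1-one (flopropione)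
Product: 8 1-[2,4,6-trihydroxy-3-[(2,4,6-trihydroxy-3-propanoylphenyl)methyl]phenyl]butan-1-one, via Mannich base 6 (not isolated), via quinone methide 7 (not isolated)
Conditions: 4 (1.05 equiv), NaOAc (1.1 equiv), MeCN, 0 °C to rt, 1 h; then 5 (3.0 equiv), 80 °C, 8 h
Reagents that add atoms: N,N-dimethylmethyleneiminium iodide, C=[N+](C)C.[I-]
Why: Phenolic Mannich reaction at one of the two equivalent free positions of 3 gives 6, which on warming loses dimethylamine to the ortho-quinone methide 7, and this is intercepted by excess 5 in a Friedel–Crafts-type conjugate addition at either of its equivalent free positions, so the electrophile/nucleophile pairing gives the mixed diarylmethane and no stereocentre arises.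

**Step 3**
Reactants: 8 1-[2,4,6-trihydroxy-3-[(2,4,6-trihydroxy-3-propanoylphenyl)methyl]phenyl]butan-1-one; 9 iodomethane
Product: 11 2-butanoyl-6-[(2,4-dihydroxy-3,3-dimethyl-6-oxo-5-propanoylcyclohexa-1,4-dien-1-yl)methyl]-3,5-dihydroxy-4,4-dimethylcyclohexa-2,5-dien-1-one (target), via bis(C-methyl) diarylmethane 10 (not isolated)
Conditions: NaOMe (7 equiv), MeOH, 0 °C; 9 (4.2 equiv) added over 2 h; 0 °C to rt, 16 h; then 1 M HCl
Reagents that add atoms: iodomethane, CI
Why: Proposed new method: twofold alkylative dearomatisation of a methylene-bridged bis(acylphloroglucinol) by fourfold SN2 C-methylation, the closest known reaction type being the NaOMe/MeI gem-dimethylation of monomeric acylphloroglucinols to acylfilicinic acids; each ring of the polyphenoxide has a single free CH that is methylated first (giving 10), the new C-methyl carbon is then the most electron-rich and least hindered ring position (the bridge-bearing carbon is shielded by the other ring and its sodium phenoxides, the acyl-bearing carbon is deactivated), so the second methyl lands there and breaks aromaticity, after which each ring is a stabilised triketone enolate that resists further methylation; no stereocentre is created.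

**Compound list**
1 | phloroglucinol (benzene-1,3,5-triol) | Oc1cc(O)cc(O)c1 | starting material
2 | butanoyl chloride | CCCC(Cl)=O | starting material
3 | 1-(2,4,6-trihydroxyphenyl)butan-1-one (butyrylphloroglucinol) | CCCC(=O)c1c(O)cc(O)cc1O | intermediate
4 | N,N-dimethylmethyleneiminium iodide (Eschenmoser's salt) | C=[N+](C)C.[I-] | starting material
5 | 1-(2,4,6-trihydroxyphenyl)propan-1-one (flopropione) | CCC(=O)c1c(O)cc(O)cc1O | starting material
6 | 1-[3-[(dimethylamino)methyl]-2,4,6-trihydroxyphenyl]butan-1-one (Mannich base) | CCCC(=O)c1c(O)cc(O)c(CN(C)C)c1O | intermediate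
7 | 2-butanoyl-3,5-dihydroxy-6-methylidenecyclohexa-2,4-dien-1-one (ortho-quinone methide) | CCCC(=O)C1=C(O)C=C(O)C(=C)C1=O | intermediate
8 | 1-[2,4,6-trihydroxy-3-[(2,4,6-trihydroxy-3-propanoylphenyl)methyl]phenyl]butan-1-one | CCCC(=O)c1c(O)cc(O)c(Cc2c(O)cc(O)c(C(=O)CC)c2O)c1O | intermediate
9 | iodomethane | CI | starting material
10 | 1-[2,4,6-trihydroxy-3-methyl-5-[(2,4,6-trihydroxy-3-methyl-5-propanoylphenyl)methyl]phenyl]butan-1-one | CCCC(=O)c1c(O)c(C)c(O)c(Cc2c(O)c(C)c(O)c(C(=O)CC)c2O)c1O | intermediate
11 | 2-butanoyl-6-[(2,4-dihydroxy-3,3-dimethyl-6-oxo-5-propanoylcyclohexa-1,4-dien-1-yl)methyl]-3,5-dihydroxy-4,4-dimethylcyclohexa-2,5-dien-1-one (mixed propionyl/butyryl albaspidin, achiral) | CCCC(=O)C1=C(O)C(C)(C)C(O)=C(CC2=C(O)C(C)(C)C(O)=C(C(=O)CC)C2=O)C1=O | target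

**Totals**
Total step count: 3. Longest linear sequence: 3 (1 → 3 → 8 → 11).

**Steps most likely to fail (highest risk first)**

Step 3 (twofold dearomatisation). The risks are a second methylation at the bridge-bearing carbon instead of the C-methyl carbon, a fifth methylation, O-methylation, and base-induced retro-Michael exchange of the two halves giving the symmetrical dimers. The fallback sets out from 3 and 5 and comes back at 11; it dearomatises the monomers and makes the bridge carbon by C–H oxidation. Treating 5 with NaOMe and 9 (2.2 equiv) in MeOH gives 3,5-dihydroxy-4,4-dimethyl-2-propanoylcyclohexa-2,5-dien-1-one F1 (propionylfilicinic acid). Treating 3 with NaOMe and 9 (3.3 equiv) gives 2-butanoyl-3,5-dihydroxy-4,4,6-trimethylcyclohexa-2,5-dien-1-one F2. Oxidation of F2 with TEMPO and Ag2O in toluene generates 2-butanoyl-3-hydroxy-4,4-dimethyl-6-methylidenecyclohex-2-ene-1,5-dione F3 in the flask. Adding F1 then gives 11 by Michael addition of its single free ring carbon to the exocyclic enone.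

Step 2 (aromatic cross-coupling). The risks are double aminomethylation of 3, further alkylation of 8 (each ring keeps one free CH), and self-trapping of 7 to the butyryl/butyryl dimer. The fallback sets out from 3 and comes back at 11; it dearomatises the electrophilic half first so that it has only one reactive ring position. Treating 3 with NaOMe and 9 (2.2 equiv) gives 2-butanoyl-3,5-dihydroxy-4,4-dimethylcyclohexa-2,5-dien-1-one F4 (butyrylfilicinic acid). With 4 this gives the single Mannich base 2-butanoyl-6-[(dimethylamino)methyl]-3,5-dihydroxy-4,4-dimethylcyclohexa-2,5-dien-1-one F5. Heating F5 with excess 5 gives 2-butanoyl-3,5-dihydroxy-4,4-dimethyl-6-[(2,4,6-trihydroxy-3-propanoylphenyl)methyl]cyclohexa-2,5-dien-1-one F6, a norflavaspidic-acid-type half-aromatic dimer. The one remaining aromatic ring of F6 is then gem-dimethylated with NaOMe and 9 (2.1 equiv) to reach 11.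

Step 1 (Friedel–Crafts butyrylation). The risks are diacylation and O-acylation. The fallback sets out from 1 and comes back at 3; it is a Houben–Hoesch reaction with butyronitrile, ZnCl2 and dry HCl in Et2O at 0 °C. This precipitates 1-(2,4,6-trihydroxyphenyl)butan-1-iminium chloride F7, which cannot react a second time, and hydrolysis in hot water gives 3.

**Further compounds**
F1 | step 3 | 3,5-dihydroxy-4,4-dimethyl-2-propanoylcyclohexa-2,5-dien-1-one | CCC(=O)C1=C(O)C(C)(C)C(O)=CC1=O
F2 | step 3 | 2-butanoyl-3,5-dihydroxy-4,4,6-trimethylcyclohexa-2,5-dien-1-one | CCCC(=O)C1=C(O)C(C)(C)C(O)=C(C)C1=O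
F3 | step 3 | 2-butanoyl-3-hydroxy-4,4-dimethyl-6-methylidenecyclohex-2-ene-1,5-dione | CCCC(=O)C1=C(O)C(C)(C)C(=O)C(=C)C1=O
F4 | step 2 | 2-butanoyl-3,5-dihydroxy-4,4-dimethylcyclohexa-2,5-dien-1-one | CCCC(=O)C1=C(O)C(C)(C)C(O)=CC1=O
F5 | step 2 | 2-butanoyl-6-[(dimethylamino)methyl]-3,5-dihydroxy-4,4-dimethylcyclohexa-2,5-dien-1-one | CCCC(=O)C1=C(O)C(C)(C)C(O)=C(CN(C)C)C1=O
F6 | step 2 | 2-butanoyl-3,5-dihydroxy-4,4-dimethyl-6-[(2,4,6-trihydroxy-3-propanoylphenyl)methyl]cyclohexa-2,5-dien-1-one | CCCC(=O)C1=C(O)C(C)(C)C(O)=C(Cc2c(O)cc(O)c(C(=O)CC)c2O)C1=O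
F7 | step 1 | 1-(2,4,6-trihydroxyphenyl)butan-1-iminium chloride | CCCC(=[NH2+])c1c(O)cc(O)cc1O.[Cl-]
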